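**Retrosynthetic overview**
1. Macrocarpal H ⇒ tris‑O‑methyl dialdehyde (final thiolate demethylation) ⇒ aryl ether lacking the two CHO groups (double ortho‑lithiation/formylation).
2. C1'–isobutyl bond ⇒ 1,4‑addition of i‑BuMgBr to an o‑quinone methide made from 3,5‑dimethoxyphenol and a 1β‑formyl‑β‑eudesmol aldehyde; C1' is controlled by C1 through allylic strain.
3. That aldehyde ⇒ trans‑decalone ester (C4 methylenation, Markovnikov hydration of the isopropenyl group, ester → CHO).
4. Decalone ester ⇒ intramolecular Diels–Alder of an acyclic 2‑silyloxydiene / (E)‑β‑methyl enoate triene. Rings A and B form together in this one step; C7 (bought) sits equatorial in the chair tether and sets C10 and C1, and C5 is secured by epimerisation.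
5. Triene ⇒ (+)‑(4R)‑limonene oxide: periodate ring cleavage, aldehyde arm homologated to a vinyl ketone, ketone arm olefinated to the enoate. The aromatic ring is bought.

Assumption: eudesmane numbering is used for the decalin (C14 methyl on C10, C15 on C4, C11 on C7); every compound that contributes non‑hydrogen atoms is numbered, and (+)‑limonene oxide (cis/trans mixture) and 3,5‑dimethoxyphenol are taken as commercial.

**Route**

Step 1
Reactants: 1 (+)‑(4R)‑limonene 1,2‑oxide (cis/trans mixture); 2 water
Product: 3 (3R)‑6‑oxo‑3‑(prop‑1‑en‑2‑yl)heptanal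
Conditions: H5IO6, THF/H2O, 0 °C → rt
Reagents that add atoms: water, O
Why: Epoxide hydrolysis followed by periodate glycol cleavage cuts only the ring C1–C2 bond, so the limonene C4 stereocentre (future C7) is untouched.

Step 2
Reactants: 3; 4 (methoxymethyl)triphenylphosphonium chloride
Product: 5 (5R)‑8‑methoxy‑5‑(prop‑1‑en‑2‑yl)oct‑7‑en‑2‑one (E/Z enol ether mixture)
Conditions: 4 (1.05 equiv), KHMDS, THF, −78 → −20 °C
Reagents that add atoms: (methoxymethyl)triphenylphosphonium chloride, COC[P+](c1ccccc1)(c1ccccc1)c1ccccc1.[Cl-]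
Why: Wittig methoxymethylenation (one‑carbon homologation) is much faster at the aldehyde than at the methyl ketone at low temperature.

Step 3
Reactants: 5; 6 trimethyl phosphonoacetate
Product: 7 methyl (2E,6R)‑9‑methoxy‑3‑methyl‑6‑(prop‑1‑en‑2‑yl)nona‑2,8‑dienoate
Conditions: NaH, THF, 0 °C → reflux; E isomer separated (expected about 4:1 E/Z)
Reagents that add atoms: trimethyl phosphonoacetate, COC(=O)CP(=O)(OC)OC
Why: Horner–Wadsworth–Emmons olefination of the methyl ketone gives mainly the E enoate; this geometry later fixes the cis relationship of C10‑Me and the C1 substituent.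

Step 4
Reactants: 7; 2 water
Product: 8 methyl (2E,6R)‑3‑methyl‑9‑oxo‑6‑(prop‑1‑en‑2‑yl)non‑2‑enoate
Conditions: 1 M HCl, THF, rt
Reagents that add atoms: water, O
Why: Mild acid hydrolysis of the methyl enol ether releases the homologated aldehyde; the enoate and isopropenyl group are stable.

Step 5
Reactants: 8; 9 vinylmagnesium bromide
Product: 10 methyl (2E,6R)‑9‑hydroxy‑3‑methyl‑6‑(prop‑1‑en‑2‑yl)undeca‑2,10‑dienoate (C9 epimers)
Conditions: 9 (1.1 equiv), THF, −78 °C
Reagents that add atoms: vinylmagnesium bromide, C=C[Mg]Br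
Why: Grignard 1,2‑addition to the aldehyde outruns attack on the β,β‑disubstituted enoate at −78 °C; the new carbinol centre is removed in the next step.

Step 6
Reactants: 10
Product: 11 methyl (2E,6R)‑3‑methyl‑9‑oxo‑6‑(prop‑1‑en‑2‑yl)undeca‑2,10‑dienoate (vinyl ketone)
Conditions: Dess–Martin periodinane, NaHCO3, CH2Cl2, 0 °C
Reagents that add atoms: none
Why: Neutral oxidation of the allylic alcohol gives the vinyl ketone without touching the other alkenes; it is used promptly.

Step 7
Reactants: 11; 12 tert‑butyldimethylsilyl triflate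
Product: 13 methyl (2E,6R,8Z)‑9‑(tert‑butyldimethylsilyloxy)‑3‑methyl‑6‑(prop‑1‑en‑2‑yl)undeca‑2,8,10‑trienoate
Conditions: TBSOTf, Et3N, CH2Cl2, −78 → 0 °C; filtered through basic alumina
Reagents that add atoms: TBSOTf, CC(C)(C)[Si](C)(C)OS(=O)(=O)C(F)(F)F
Why: Soft enolisation of the vinyl ketone toward its only α‑CH2 gives the (Z)‑2‑silyloxy‑1,3‑diene, with the tether trans to the vinyl group as the cycloaddition requires.

Step 8
Reactants: 13
Product: 14 methyl 4‑(TBS‑oxy)‑8a‑methyl‑6‑(prop‑1‑en‑2‑yl)‑1,2,4a,5,6,7,8,8a‑octahydronaphthalene‑1‑carboxylate (1‑CO2Me, 6‑isopropenyl and 8a‑Me all β; 4a‑H α)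
Conditions: toluene (0.01 M), BHT, 180 °C, sealed tube
Reagents that add atoms: none
Why: Intramolecular Diels–Alder reaction forming both carbocycles. The electron‑rich diene terminus C5 bonds to the enoate β‑carbon C10. A chair tether with the C7 isopropenyl equatorial and the ester endo gives the trans‑decalin with 10β‑Me, and the E‑enoate places CO2Me cis to that methyl (1β).

Step 9
Reactants: 14
Product: 15 methyl 8a‑methyl‑4‑oxo‑6‑(prop‑1‑en‑2‑yl)decahydronaphthalene‑1‑carboxylate (trans‑fused; same relative configuration)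
Conditions: TBAF, AcOH, THF, 0 °C; then K2CO3, MeOH, rt
Reagents that add atoms: none
Why: Desilylation unmasks the C4 ketone and mild base equilibrates C5 (α to the ketone) to the more stable trans fusion, converging any cis‑fused adduct of the same C10 configuration; the less acidic C1–H of the ester is not affected.

Step 10
Reactants: 15; 16 dioxygen
Product: 17 methyl 6‑(2‑hydroxypropan‑2‑yl)‑8a‑methyl‑4‑oxodecahydronaphthalene‑1‑carboxylate
Conditions: Co(acac)2 (20 mol %), PhSiH3, O2 (1 atm), THF, rt
Reagents that add atoms: dioxygen, O=O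
Why: Mukaiyama hydration is Markovnikov at the isopropenyl group, the only alkene present, and leaves the ketone and ester alone.

Step 11
Reactants: 17; 18 methyltriphenylphosphonium bromide
Product: 19 methyl 6‑(2‑hydroxypropan‑2‑yl)‑8a‑methyl‑4‑methylidenedecahydronaphthalene‑1‑carboxylate (β‑eudesmol 1β‑carboxylate methyl ester)
Conditions: 18 (3 equiv), KOtBu, THF, 0 °C → rt
Reagents that add atoms: methyltriphenylphosphonium bromide, C[P+](c1ccccc1)(c1ccccc1)c1ccccc1.[Br-]
Why: Wittig methylenation is selective for the ketone over the hindered ester; the extra ylide is consumed by the tertiary OH, and C5 stays in its thermodynamic trans configuration.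

Step 12
Reactants: 19
Product: 20 6‑(2‑hydroxypropan‑2‑yl)‑8a‑methyl‑4‑methylidenedecahydronaphthalene‑1‑carbaldehyde (1β‑formyl‑β‑eudesmol)
Conditions: DIBAL‑H (2.3 equiv), CH2Cl2, −78 °C; Rochelle salt work‑up
Reagents that add atoms: none
Why: The hindered ester next to quaternary C10 gives a tetrahedral aluminate that is stable at −78 °C, so reduction stops at the aldehyde.

Step 13
Reactants: 20; 21 3,5‑dimethoxyphenol; 22 isobutylmagnesium bromide
Product: 23 2‑[(1S)‑3‑methyl‑1‑(1β‑eudesm‑4(15)‑en‑11‑ol‑1‑yl)butyl]‑3,5‑dimethoxyphenol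
Conditions: 21 + EtMgBr (1 equiv), Et2O → toluene; add 20, rt; then 22 (5 equiv), THF/toluene, 0 → 50 °C (one pot)
Reagents that add atoms: 3,5‑dimethoxyphenol, COc1cc(O)cc(OC)c1; isobutylmagnesium bromide, CC(C)C[Mg]Br
Why: Magnesium phenoxide ortho‑hydroxyalkylation (Casiraghi) is followed by Mg‑assisted elimination to the o‑quinone methide and 1,4‑addition of the Grignard reagent. With C1–H eclipsing the exocyclic C=C (A1,3 strain), isobutyl enters anti to quaternary C10, which gives (1'S).

Step 14
Reactants: 23; 24 iodomethane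
Product: 25 the 2,4,6‑trimethoxyphenyl analogue of 23
Conditions: MeI, K2CO3, acetone, reflux
Reagents that add atoms: iodomethane, CI
Why: Williamson methylation of the phenol only (the tertiary alcohol is inert) gives an arene whose two ring hydrogens are each flanked by two OMe directing groups.

Step 15
Reactants: 25; 26 N,N‑dimethylformamide
Product: 27 2,4,6‑trimethoxy‑5‑[(1S)‑3‑methyl‑1‑(1β‑eudesm‑4(15)‑en‑11‑ol‑1‑yl)butyl]benzene‑1,3‑dicarbaldehyde
Conditions: n‑BuLi/TMEDA, THF, 0 °C; DMF, −78 → 0 °C; second n‑BuLi/TMEDA then DMF in the same flask; aq. NH4Cl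
Reagents that add atoms: DMF, CN(C)C=O
Why: Directed ortho‑metalation between two OMe groups and formylation; the first formyl group is protected in situ as its α‑amino alkoxide during the second lithiation, and the tertiary OH is carried as its alkoxide.

Step 16
Reactants: 27
Product: 28 Macrocarpal H
Conditions: lithium p‑thiocresolate (excess), HMPA/toluene, reflux; acidic work‑up
Reagents that add atoms: none
Why: SN2 O‑demethylation by thiolate; all three OMe groups are ortho to a formyl group and so are activated, and the non‑acidic conditions spare the exocyclic alkene, tertiary alcohol and both stereocentres of the side chain.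

**Compound list**
1 | (+)‑(4R)‑limonene 1,2‑oxide | CC12OC1C[C@@H](CC2)C(C)=C | starting material
2 | water | O | starting material (reagent)
3 | (3R)‑6‑oxo‑3‑(prop‑1‑en‑2‑yl)heptanal | CC(=O)CC[C@@H](C(C)=C)CC=O | intermediate
4 | (methoxymethyl)triphenylphosphonium chloride | COC[P+](c1ccccc1)(c1ccccc1)c1ccccc1.[Cl-] | starting material (reagent)
5 | (5R)‑8‑methoxy‑5‑(prop‑1‑en‑2‑yl)oct‑7‑en‑2‑one | CC(=O)CC[C@@H](C(C)=C)CC=COC | intermediate
6 | trimethyl phosphonoacetate | COC(=O)CP(=O)(OC)OC | starting material (reagent)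
7 | methyl (2E,6R)‑9‑methoxy‑3‑methyl‑6‑(prop‑1‑en‑2‑yl)nona‑2,8‑dienoate | COC(=O)/C=C(\C)CC[C@@H](C(C)=C)CC=COC | intermediate
8 | methyl (2E,6R)‑3‑methyl‑9‑oxo‑6‑(prop‑1‑en‑2‑yl)non‑2‑enoate | COC(=O)/C=C(\C)CC[C@@H](C(C)=C)CCC=O | intermediate
9 | vinylmagnesium bromide | C=C[Mg]Br | starting material (reagent)
10 | methyl (2E,6R)‑9‑hydroxy‑3‑methyl‑6‑(prop‑1‑en‑2‑yl)undeca‑2,10‑dienoate | COC(=O)/C=C(\C)CC[C@@H](C(C)=C)CCC(O)C=C | intermediate
11 | methyl (2E,6R)‑3‑methyl‑9‑oxo‑6‑(prop‑1‑en‑2‑yl)undeca‑2,10‑dienoate | COC(=O)/C=C(\C)CC[C@@H](C(C)=C)CCC(=O)C=C | intermediate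
12 | tert‑butyldimethylsilyl triflate | CC(C)(C)[Si](C)(C)OS(=O)(=O)C(F)(F)F | starting material (reagent)
13 | methyl (2E,6R,8Z)‑9‑(TBS‑oxy)‑3‑methyl‑6‑(prop‑1‑en‑2‑yl)undeca‑2,8,10‑trienoate | COC(=O)/C=C(\C)CC[C@@H](C(C)=C)C/C=C(\O[Si](C)(C)C(C)(C)C)C=C | intermediate
14 | IMDA adduct (silyl enol ether, trans‑fused) | CC(C)(C)[Si](C)(C)OC1=CC[C@@H](C(=O)OC)[C@]2(C)CC[C@@H](C(C)=C)C[C@@H]12 | intermediate
15 | trans‑decalone ester | O=C1CC[C@@H](C(=O)OC)[C@]2(C)CC[C@@H](C(C)=C)C[C@@H]12 | intermediate
16 | dioxygen | O=O | starting material (reagent)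
17 | hydroxy keto ester | O=C1CC[C@@H](C(=O)OC)[C@]2(C)CC[C@@H](C(C)(C)O)C[C@@H]12 | intermediate
18 | methyltriphenylphosphonium bromide | C[P+](c1ccccc1)(c1ccccc1)c1ccccc1.[Br-] | starting material (reagent)
19 | 4‑methylidene hydroxy ester | C=C1CC[C@@H](C(=O)OC)[C@]2(C)CC[C@@H](C(C)(C)O)C[C@@H]12 | intermediate
20 | 1β‑formyl‑β‑eudesmol | C=C1CC[C@@H](C=O)[C@]2(C)CC[C@@H](C(C)(C)O)C[C@@H]12 | intermediate
21 | 3,5‑dimethoxyphenol | COc1cc(O)cc(OC)c1 | starting material
22 | isobutylmagnesium bromide | CC(C)C[Mg]Br | starting material (reagent)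
23 | alkylated dimethoxyphenol | C=C1CC[C@@H]([C@H](CC(C)C)c2c(O)cc(OC)cc2OC)[C@]2(C)CC[C@@H](C(C)(C)O)C[C@@H]12 | intermediate
24 | iodomethane | CI | starting material (reagent)
25 | trimethoxyaryl intermediate | C=C1CC[C@@H]([C@H](CC(C)C)c2c(OC)cc(OC)cc2OC)[C@]2(C)CC[C@@H](C(C)(C)O)C[C@@H]12 | intermediate
26 | N,N‑dimethylformamide | CN(C)C=O | starting material (reagent)
27 | tris‑O‑methyl macrocarpal H | C=C1CC[C@@H]([C@H](CC(C)C)c2c(OC)c(C=O)c(OC)c(C=O)c2OC)[C@]2(C)CC[C@@H](C(C)(C)O)C[C@@H]12 | intermediate
28 | Macrocarpal H | C=C1CC[C@@H]([C@H](CC(C)C)c2c(O)c(C=O)c(O)c(C=O)c2O)[C@]2(C)CC[C@@H](C(C)(C)O)C[C@@H]12 | target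

**Totals**
Total steps: 16. Longest linear sequence: 16 (from 1; all other partners are purchased).

**Three steps most likely to fail**
1. Step 8 (IMDA creating quaternary C10). It may be sluggish, and a cis‑fused pathway with the enoate terminus axial on the tether would give the C10 epimer. Fallback: give up the concerted thermal cycloaddition and close the decalin stepwise from vinyl ketone 11 by an anionic or Lewis‑acid intramolecular double Michael reaction (LiHMDS, or TMSI/HMDS), then equilibrate as in step 9.
2. Step 13 (o‑quinone methide alkylation). Risks are β‑hydride reduction by i‑BuMgBr, tautomerisation of the quinone methide to the styrene (which would scramble C1), and modest selectivity at C1'. Fallback: switch to a benzylic‑cation route. Add 2,4,6‑trimethoxyphenyllithium to the aldehyde (this also removes step 14), ionise the carbinol with BF3·OEt2 and trap with (2‑methylallyl)trimethylsilane. This is run on the C4‑ketal series so the methallyl group can be hydrogenated to isobutyl before the C4 methylenation.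
3. Steps 15–16 (late double formylation and triple demethylation). The second lithiation may be incomplete and the thiolate demethylation is forcing. Fallback: change the protecting‑group plan to MOM ethers (bis‑MOM phenol partner, MOM capping after step 13) so the final deprotection is mild acid, and install the CHO groups by NBS dibromination followed by Br/Li exchange and DMF.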